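**Plan**

- Retrosynthesis: the helper bonds come off first (thirteen benzyl C–O and four aryl C–Br bonds). The biaryl bond between C6' of ring B of the epicatechin-gallate (ECG) half and C2' of ring B of the epigallocatechin-gallate (EGCG) half is cut next. Each half is then cut at its gallate ester C3–O bond, and the ECG half also at its catechol ketal, back to (−)-epicatechin, (−)-epigallocatechin and one shared protected gallic acid.
- Forward: no ring is built, both chroman systems are inherited. The ECG half comes from (−)-epicatechin (catechol ketal, benzylation, gallate ester, ring-A bromination, ketal removal). The EGCG half comes from (−)-epigallocatechin (benzylation of the five phenols, gallate ester, ring-A bromination). One conjugate arylation joins them and one hydrogenolysis removes every helper.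
- Enabling feature: ring B of the ECG half is a catechol (O3', O4'), and in its o-quinone the carbon to be bonded, C6', is the β-carbon of the C4'=O/C5'=C6' enone. The partner carbon C2' of ring B of the EGCG half lies ortho to O3' and para to O5' and is equivalent to C6'. An acceptor and a donor carbon therefore meet at the oxidation level of the product, with no halogen or metal on either.
- Helpers: benzyl ethers on every other phenol stop redox exchange and benzotropolone formation; bromine at C6 and C8 of both A rings blocks the otherwise most nucleophilic arene positions.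
- Stereochemistry: all four stereocentres (2R,3R in each half) are bought with the two natural flavan-3-ols and no bond to them is broken; the biaryl axis forms under substrate control.

Key step: step 9

Assumption: the target structure defines four stereocentres but not the sense of the biaryl axis, so the route controls the stereocentres and treats the axis as formed under substrate control; any pair of atropisomers would be separated by chromatography at the protected biaryl or at the final product.

**Route**

Step 1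
Reactants: 1 (−)-epicatechin
Product: 2 3',4'-O-diphenylmethylene-(−)-epicatechin
Conditions: Ph2CCl2 (1.2 equiv), K2CO3, MeCN, rt, argon
Reagents that add atoms: dichlorodiphenylmethane, ClC(Cl)(c1ccccc1)c1ccccc1
Why: Cyclic ketal formation by double substitution: only the ortho-related O3'/O4' pair of ring B can close the five-membered 2,2-diphenyl-1,3-benzodioxole, whereas mono-adducts at the meta-related ring-A phenols should revert on aqueous work-up, and no stereocentre is touched.

Step 2
Reactants: 2 3',4'-O-diphenylmethylene-(−)-epicatechin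
Product: 3 5,7-di-O-benzyl-3',4'-O-diphenylmethylene-(−)-epicatechin
Conditions: BnBr (2.2 equiv), K2CO3, DMF, 0 °C to rt, argon
Reagents that add atoms: benzyl bromide, BrCc1ccccc1
Why: Williamson ether synthesis in which K2CO3 deprotonates only the two ring-A phenols, so the secondary 3-OH should stay free.

Step 3
Reactants: 3 5,7-di-O-benzyl-3',4'-O-diphenylmethylene-(−)-epicatechin; 4 3,4,5-tris(benzyloxy)benzoic acid
Product: 5 5,7-di-O-benzyl-3',4'-O-diphenylmethylene-(−)-epicatechin 3-O-[3,4,5-tris(benzyloxy)benzoate]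
Conditions: DCC, DMAP (cat.), CH2Cl2, rt
Reagents that add atoms: none
Why: Steglich esterification of the axial 3-OH through the acylpyridinium ion; the C3–O bond is not broken, so the configuration is retained.

Step 4
Reactants: 5 5,7-di-O-benzyl-3',4'-O-diphenylmethylene-(−)-epicatechin 3-O-[3,4,5-tris(benzyloxy)benzoate]
Product: 6 6,8-dibromo derivative of 5
Conditions: NBS (2.1 equiv), CH2Cl2, −20 °C to rt, dark
Reagents that add atoms: N-bromosuccinimide, O=C1CCC(=O)N1Br
Why: Electrophilic aromatic bromination: C6 and C8 of ring A each lie ortho or para to three oxygen donors and should react well ahead of the benzodioxole ring and the ester-deactivated galloyl ring, which installs the two blocking groups.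

Step 5
Reactants: 6 6,8-dibromo derivative of 5
Product: 7 5,7-di-O-benzyl-6,8-dibromo-(−)-epicatechin 3-O-[3,4,5-tris(benzyloxy)benzoate] with free 3',4'-catechol
Conditions: AcOH/H2O/THF (4:1:1), reflux
Reagents that add atoms: none
Why: Acid-catalysed hydrolysis of the benzophenone ketal frees the ring-B catechol, while benzyl ethers, aryl bromides and the gallate ester are inert to aqueous acetic acid.

Step 6
Reactants: 8 (−)-epigallocatechin
Product: 9 penta-O-benzyl-(−)-epigallocatechin
Conditions: BnBr (5.5 equiv), K2CO3, DMF, degassed, 0 °C to rt, argon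
Reagents that add atoms: benzyl bromide, BrCc1ccccc1
Why: Williamson ether synthesis in which K2CO3 deprotonates only the five phenols, so the secondary 3-OH should stay free, while exclusion of air protects the pyrogallol ring B until it is capped and no stereocentre is touched.

Step 7
Reactants: 9 penta-O-benzyl-(−)-epigallocatechin; 4 3,4,5-tris(benzyloxy)benzoic acid
Product: 10 octa-O-benzyl-(−)-epigallocatechin 3-gallate
Conditions: DCC, DMAP (cat.), CH2Cl2, rt
Reagents that add atoms: none
Why: Steglich esterification of the axial 3-OH through the acylpyridinium ion; the C3–O bond is not broken, so the configuration is retained.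

Step 8
Reactants: 10 octa-O-benzyl-(−)-epigallocatechin 3-gallate
Product: 11 6,8-dibromo-octa-O-benzyl-(−)-epigallocatechin 3-gallate
Conditions: NBS (2.1 equiv), CH2Cl2, −20 °C to rt, dark
Reagents that add atoms: N-bromosuccinimide, O=C1CCC(=O)N1Br
Why: Electrophilic aromatic bromination at C6 and C8 of ring A, which are activated by three oxygens each, whereas the free CH positions of ring B have only two activating oxygens and a bulky neighbour and should stay unsubstituted at two equivalents of reagent.

Step 9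
Reactants: 7 free-catechol ECG half (1 equiv); 11 6,8-dibromo-octa-O-benzyl-(−)-epigallocatechin 3-gallate (1.3 equiv)
Product: 13 tetrabromo-trideca-O-benzyl-theasinensin F, via ortho-quinone 12 (not isolated)
Conditions: Ag2O, Na2SO4, CH2Cl2, −20 °C, filtration under argon; filtrate added slowly to 11, Sc(OTf)3 (10 mol %), CH2Cl2, −40 to 0 °C
Reagents that add atoms: none
Why: Proposed new method: Ag2O dehydrogenates only the free catechol of 7 to the 4-substituted o-quinone 12, Sc(OTf)3 chelates its two carbonyl oxygens, C2' of ring B of 11 (ortho to O3', para to O5') attacks C6' of 12, the β-carbon of the C4'=O/C5'=C6' enone, and the σ-complex rearomatises by proton loss and enolisation to the catechol 13. The closest known reaction types are the acid-catalysed Friedel–Crafts-type 1,4-arylation of quinones by alkoxyarenes and the addition of phenolic carbon nucleophiles to flavan-3-ol o-quinones at C6', the polarity by which catechol and pyrogallol B rings couple on oxidation; what is new is a fully etherified pyrogallol ring as the donor under Lewis acid catalysis. No ring is closed and no stereocentre is formed; the only new stereoelement is the biaryl axis, which arises under substrate control from the two flanking (2R)-chromanyl groups and is left open by the target structure. The step needs site selectivity among the arenes: C6 and C8 of both A rings carry bromine, both galloyl rings are deactivated by their ester carbonyl and C2'/C6' of the donor ring are equivalent, so only one constitution can result on the donor side, while on the acceptor the 1,4-position C6' is favoured over the 1,6-positions C2' and C5'. It also needs freedom from redox exchange and over-oxidation: the donor ring is a tri-ether that cannot be dehydrogenated to a quinone, and 12 is added slowly to an excess of 11 so that the product catechol does not meet free quinone. The C2 and C3 stereocentres stay untouched provided 12 is consumed before it tautomerises to a quinone methide at C2, which the low temperature and base-free medium are meant to ensure.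

Step 10
Reactants: 13 tetrabromo-trideca-O-benzyl-theasinensin F
Product: 14 theasinensin F
Conditions: H2 (1 atm), Pd(OH)2/C, NaOAc (4.4 equiv), THF/MeOH, rt; filtration and reversed-phase chromatography under argon
Reagents that add atoms: none
Why: Palladium-catalysed hydrogenolysis should cleave the thirteen benzyl ethers and the four aryl C–Br bonds in one operation, acetate buffering the HBr, while the ester groups and the four stereocentres are not affected.

**Compound list**

1 | (−)-epicatechin, (2R,3R)-2-(3,4-dihydroxyphenyl)chromane-3,5,7-triol | O[C@@H]1Cc2c(O)cc(O)cc2O[C@@H]1c1ccc(O)c(O)c1 | starting material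
2 | 3',4'-O-diphenylmethylene-(−)-epicatechin, (2R,3R)-2-(2,2-diphenyl-1,3-benzodioxol-5-yl)chromane-3,5,7-triol | O[C@@H]1Cc2c(O)cc(O)cc2O[C@@H]1c1ccc2OC(c3ccccc3)(c3ccccc3)Oc2c1 | intermediate
3 | (2R,3R)-5,7-bis(benzyloxy)-2-(2,2-diphenyl-1,3-benzodioxol-5-yl)chroman-3-ol | O[C@@H]1Cc2c(OCc3ccccc3)cc(OCc3ccccc3)cc2O[C@@H]1c1ccc2OC(c3ccccc3)(c3ccccc3)Oc2c1 | intermediate
4 | 3,4,5-tris(benzyloxy)benzoic acid | OC(=O)c1cc(OCc2ccccc2)c(OCc2ccccc2)c(OCc2ccccc2)c1 | starting material
5 | (2R,3R)-5,7-bis(benzyloxy)-2-(2,2-diphenyl-1,3-benzodioxol-5-yl)chroman-3-yl 3,4,5-tris(benzyloxy)benzoate | O=C(O[C@@H]1Cc2c(OCc3ccccc3)cc(OCc3ccccc3)cc2O[C@@H]1c1ccc2OC(c3ccccc3)(c3ccccc3)Oc2c1)c1cc(OCc2ccccc2)c(OCc2ccccc2)c(OCc2ccccc2)c1 | intermediate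
6 | (2R,3R)-5,7-bis(benzyloxy)-6,8-dibromo-2-(2,2-diphenyl-1,3-benzodioxol-5-yl)chroman-3-yl 3,4,5-tris(benzyloxy)benzoate | O=C(O[C@@H]1Cc2c(OCc3ccccc3)c(Br)c(OCc3ccccc3)c(Br)c2O[C@@H]1c1ccc2OC(c3ccccc3)(c3ccccc3)Oc2c1)c1cc(OCc2ccccc2)c(OCc2ccccc2)c(OCc2ccccc2)c1 | intermediate
7 | (2R,3R)-5,7-bis(benzyloxy)-6,8-dibromo-2-(3,4-dihydroxyphenyl)chroman-3-yl 3,4,5-tris(benzyloxy)benzoate | O=C(O[C@@H]1Cc2c(OCc3ccccc3)c(Br)c(OCc3ccccc3)c(Br)c2O[C@@H]1c1ccc(O)c(O)c1)c1cc(OCc2ccccc2)c(OCc2ccccc2)c(OCc2ccccc2)c1 | intermediate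
8 | (−)-epigallocatechin, (2R,3R)-2-(3,4,5-trihydroxyphenyl)chromane-3,5,7-triol | O[C@@H]1Cc2c(O)cc(O)cc2O[C@@H]1c1cc(O)c(O)c(O)c1 | starting material
9 | penta-O-benzyl-(−)-epigallocatechin, (2R,3R)-5,7-bis(benzyloxy)-2-[3,4,5-tris(benzyloxy)phenyl]chroman-3-ol | O[C@@H]1Cc2c(OCc3ccccc3)cc(OCc3ccccc3)cc2O[C@@H]1c1cc(OCc2ccccc2)c(OCc2ccccc2)c(OCc2ccccc2)c1 | intermediate
10 | octa-O-benzyl-(−)-epigallocatechin 3-gallate, (2R,3R)-5,7-bis(benzyloxy)-2-[3,4,5-tris(benzyloxy)phenyl]chroman-3-yl 3,4,5-tris(benzyloxy)benzoate | O=C(O[C@@H]1Cc2c(OCc3ccccc3)cc(OCc3ccccc3)cc2O[C@@H]1c1cc(OCc2ccccc2)c(OCc2ccccc2)c(OCc2ccccc2)c1)c1cc(OCc2ccccc2)c(OCc2ccccc2)c(OCc2ccccc2)c1 | intermediate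
11 | (2R,3R)-5,7-bis(benzyloxy)-6,8-dibromo-2-[3,4,5-tris(benzyloxy)phenyl]chroman-3-yl 3,4,5-tris(benzyloxy)benzoate | O=C(O[C@@H]1Cc2c(OCc3ccccc3)c(Br)c(OCc3ccccc3)c(Br)c2O[C@@H]1c1cc(OCc2ccccc2)c(OCc2ccccc2)c(OCc2ccccc2)c1)c1cc(OCc2ccccc2)c(OCc2ccccc2)c(OCc2ccccc2)c1 | intermediate
12 | ortho-quinone of 7, (2R,3R)-5,7-bis(benzyloxy)-6,8-dibromo-2-(3,4-dioxocyclohexa-1,5-dien-1-yl)chroman-3-yl 3,4,5-tris(benzyloxy)benzoate | O=C(O[C@@H]1Cc2c(OCc3ccccc3)c(Br)c(OCc3ccccc3)c(Br)c2O[C@@H]1C1=CC(=O)C(=O)C=C1)c1cc(OCc2ccccc2)c(OCc2ccccc2)c(OCc2ccccc2)c1 | intermediate (not isolated)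
13 | tetrabromo-trideca-O-benzyl-theasinensin F: biaryl from C6' of ring B (free 3',4'-catechol) of 7 to C2' of ring B of 11; all other thirteen phenols are benzyl ethers, C6 and C8 of both A rings carry bromine, (2R,3R) in both halves | O=C(O[C@@H]1Cc2c(OCc3ccccc3)c(Br)c(OCc3ccccc3)c(Br)c2O[C@@H]1c1cc(O)c(O)cc1-c1c([C@H]2Oc3c(Br)c(OCc4ccccc4)c(Br)c(OCc4ccccc4)c3C[C@H]2OC(=O)c2cc(OCc3ccccc3)c(OCc3ccccc3)c(OCc3ccccc3)c2)cc(OCc2ccccc2)c(OCc2ccccc2)c1OCc1ccccc1)c1cc(OCc2ccccc2)c(OCc2ccccc2)c(OCc2ccccc2)c1 | intermediate
14 | theasinensin F, (2R,3R) in both flavan-3-ol gallate halves | O=C(O[C@@H]1Cc2c(O)cc(O)cc2O[C@@H]1c1cc(O)c(O)cc1-c1c([C@H]2Oc3cc(O)cc(O)c3C[C@H]2OC(=O)c2cc(O)c(O)c(O)c2)cc(O)c(O)c1O)c1cc(O)c(O)c(O)c1 | target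

**Step count**

Total steps: 10. Longest linear sequence: 7 (steps 1 to 5, 9 and 10).

**Steps most likely to fail**

1. Step 9. The hindered tri-ether ring may add too slowly to the o-quinone, so that the quinone is lost by self-condensation or by tautomerisation to a quinone methide with erosion of the C2 configuration, and the product catechol may be re-oxidised by unreacted quinone. The fallback sets out from 6 and 11 and comes back to the route at 14. Compound 6 is iodinated at C6' of the benzodioxole ring, para to O3' (NIS, cat. TFA, CH2Cl2/MeCN, 0 °C), to give the aryl iodide F1. Miyaura borylation of this iodide (B2pin2, PdCl2(dppf), KOAc, dioxane, 80 °C) should give the pinacol boronate F2, the C–I bond reacting ahead of the doubly ortho-oxygenated C–Br bonds. Compound 11 is iodinated at C2' of ring B under the same conditions to give the aryl iodide F3. Suzuki–Miyaura coupling of the boronate with this iodide (Pd(OAc)2, SPhos, K3PO4, toluene/H2O, 70 °C) should give the fully protected biaryl F4. Hydrogenolysis under the conditions of step 10, which also cleaves the diphenylmethylene ketal, then gives 14.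

2. Step 10. Seventeen reductive cleavages on one large, poorly soluble molecule may stall through catalyst poisoning by bromide, leaving partially protected material, and the freed polyphenol may oxidise in air during isolation. The fallback sets out from 13 and comes back at 14 without hydrogen gas. The four C–Br bonds are removed first by formate reduction on zerovalent palladium formed in the flask (Pd(OAc)2, PPh3, HCO2Na, DMF, 80 °C), giving the bromine-free trideca-O-benzyl biaryl F5. The thirteen benzyl ethers are then cleaved by Lewis acid with a cation scavenger (BCl3, pentamethylbenzene, CH2Cl2, −78 °C), giving 14.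

3. Step 6. Fivefold alkylation of the free polyphenol under base may be accompanied by C-benzylation of ring A, base-induced epimerisation at C2 through ring opening of the phenoxide, and air oxidation of the pyrogallol ring before it is capped. The fallback sets out from 8 and comes back at 9, and never exposes the free polyphenol to base. Compound 8 is peracetylated (Ac2O, pyridine, rt) to give hexa-O-acetyl-(−)-epigallocatechin F6. One-pot deacetylation–benzylation (BnCl, NaH, H2O added slowly, DMF, 0 °C to rt) cleaves each aryl acetate by hydroxide formed in the flask and benzylates each phenoxide as it appears, which should give 3-O-acetyl-penta-O-benzyl-(−)-epigallocatechin F7 with the less reactive alkyl acetate intact. Methanolysis of the 3-O-acetate (K2CO3 cat., MeOH/THF, rt) then gives 9.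

**Further compounds**

F1 | step 9 | (2R,3R)-5,7-bis(benzyloxy)-6,8-dibromo-2-(6-iodo-2,2-diphenyl-1,3-benzodioxol-5-yl)chroman-3-yl 3,4,5-tris(benzyloxy)benzoate | O=C(O[C@@H]1Cc2c(OCc3ccccc3)c(Br)c(OCc3ccccc3)c(Br)c2O[C@@H]1c1cc2OC(c3ccccc3)(c3ccccc3)Oc2cc1I)c1cc(OCc2ccccc2)c(OCc2ccccc2)c(OCc2ccccc2)c1
F2 | step 9 | pinacol boronate of F1, with 4,4,5,5-tetramethyl-1,3,2-dioxaborolan-2-yl in place of iodine | O=C(O[C@@H]1Cc2c(OCc3ccccc3)c(Br)c(OCc3ccccc3)c(Br)c2O[C@@H]1c1cc2OC(c3ccccc3)(c3ccccc3)Oc2cc1B1OC(C)(C)C(C)(C)O1)c1cc(OCc2ccccc2)c(OCc2ccccc2)c(OCc2ccccc2)c1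
F3 | step 9 | (2R,3R)-5,7-bis(benzyloxy)-6,8-dibromo-2-[3,4,5-tris(benzyloxy)-2-iodophenyl]chroman-3-yl 3,4,5-tris(benzyloxy)benzoate | O=C(O[C@@H]1Cc2c(OCc3ccccc3)c(Br)c(OCc3ccccc3)c(Br)c2O[C@@H]1c1cc(OCc2ccccc2)c(OCc2ccccc2)c(OCc2ccccc2)c1I)c1cc(OCc2ccccc2)c(OCc2ccccc2)c(OCc2ccccc2)c1
F4 | step 9 | 3',4'-O-diphenylmethylene ketal of 13 (fully protected biaryl) | O=C(O[C@@H]1Cc2c(OCc3ccccc3)c(Br)c(OCc3ccccc3)c(Br)c2O[C@@H]1c1cc2OC(c3ccccc3)(c3ccccc3)Oc2cc1-c1c([C@H]2Oc3c(Br)c(OCc4ccccc4)c(Br)c(OCc4ccccc4)c3C[C@H]2OC(=O)c2cc(OCc3ccccc3)c(OCc3ccccc3)c(OCc3ccccc3)c2)cc(OCc2ccccc2)c(OCc2ccccc2)c1OCc1ccccc1)c1cc(OCc2ccccc2)c(OCc2ccccc2)c(OCc2ccccc2)c1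
F5 | step 10 | trideca-O-benzyl-theasinensin F (13 without its four bromine atoms) | O=C(O[C@@H]1Cc2c(OCc3ccccc3)cc(OCc3ccccc3)cc2O[C@@H]1c1cc(O)c(O)cc1-c1c([C@H]2Oc3cc(OCc4ccccc4)cc(OCc4ccccc4)c3C[C@H]2OC(=O)c2cc(OCc3ccccc3)c(OCc3ccccc3)c(OCc3ccccc3)c2)cc(OCc2ccccc2)c(OCc2ccccc2)c1OCc1ccccc1)c1cc(OCc2ccccc2)c(OCc2ccccc2)c(OCc2ccccc2)c1
F6 | step 6 | hexa-O-acetyl-(−)-epigallocatechin, (2R,3R)-5,7-diacetoxy-2-(3,4,5-triacetoxyphenyl)chroman-3-yl acetate | CC(=O)O[C@@H]1Cc2c(OC(C)=O)cc(OC(C)=O)cc2O[C@@H]1c1cc(OC(C)=O)c(OC(C)=O)c(OC(C)=O)c1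
F7 | step 6 | 3-O-acetyl-penta-O-benzyl-(−)-epigallocatechin, (2R,3R)-5,7-bis(benzyloxy)-2-[3,4,5-tris(benzyloxy)phenyl]chroman-3-yl acetate | CC(=O)O[C@@H]1Cc2c(OCc3ccccc3)cc(OCc3ccccc3)cc2O[C@@H]1c1cc(OCc2ccccc2)c(OCc2ccccc2)c(OCc2ccccc2)c1
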